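The data are simulated from invented constants; scatter was added.

Time pulled the two earlier flasks, ash and alder, apart: the ratio c(isomer of the product)/c(target) stood at 0.617 and 0.591 at 0.500 h, but at 0.822 and 0.701 at 6.00 h.

| flask | substrate | remark | time |
|---|---|---|---|
| ash | 14 mM | run made earlier |  |
| alder | 22 mM | run made earlier |  |
| flask | 10 mM |  | 6.0 h |

- ash (time / h: isomer of the product / %, target / %): 0.500: 13.2, 21.4; 1.50: 31.8, 48.9; 3.00: 38.9, 56.7; 4.00: 42.1, 57.2; 6.00: 45.2, 55.0
- alder (time / h: isomer of the product / %, target / %): 0.500: 13.3, 22.5; 1.50: 30.2, 50.3; 3.00: 37.8, 59.0; 4.00: 39.5, 59.0; 6.00: 41.5, 59.2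

(each reading ± 0.5 percentage points)

- target is meant together with its crystals
- solid, in amounts per volume of the solution: crystals
- steps under discussion: intermediate <-> target; intermediate <-> isomer of the product; crystals <-> target; substrate -> intermediate

- ratio of isomer of the product to target at 3.0 min
- ratio of isomer of the product to target at 30 min
- ratio of isomer of the product to target at 6.0 h

I took the mean of the two ratios read at 0.500 h, 0.604, as my figure for the flask at 30 min. No reading stands before 0.500 h, so for 3.0 min I could carry that mean back only as a guess.

Late, the charge mattered. From 3.00 h to 6.00 h the isomer rose by 0.294 mM h⁻¹ in ash and 0.271 mM h⁻¹ in alder, close figures for different charges. So I supposed that crystals held c(target) steady in both, leaking a fixed amount per volume into the isomer. The two readings at 6.00 h then gave that amount, 1.42 mM, and a fixed isomer share, 35.0%. For the flask this gave 14.2%; that is the leak number, the leaked amount as a share of the charge. The isomer share became 49.3%, and with target taking the rest, the ratio was 0.971. The number needs the fixed share beside it, and it does not reach the early times, where ash and alder show little effect of charge.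

The forecast gave 0.59, 0.605 and 0.84, reasoning that the flask “should stay unsaturated and no crystals should form”, which differs from my reckoning.

The flask gave 0.423 at 3.0 min, 0.603 at 30 min and 0.952 at 6.0 h.

    intermediate ⇌ target (K = 1.00, k = 0.00191 s⁻¹)
    intermediate ⇌ isomer of the product (K = 260, k = 7.20 × 10⁻⁴ s⁻¹)
    crystals ⇌ target, rate k3*(cs3 - [target]) while solid is left; crystals form when [target] > cs3 (solubility = 0.140 mM, k = 0.00366 s⁻¹)
    substrate → intermediate (k = 3.52 × 10⁻⁴ s⁻¹)

In the flask, substrate fed the intermediate with a half-life of 0.55 h by that step while target crystallised, and by 3.00 h crystals stood at 53.7% within 55.1% target, with substrate at 2.23%. By 6.00 h crystals had fallen to 49.5% while the isomer rose from 41.2% to 48.3%, against 49.3% from 35.0% plus the leak number 14.2%. The neighbour charged with 4.0 mM has a leak number of 35.6%, which reads as a ratio of 2.40, and that neighbour stood at 2.25 at 6.00 h.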